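**Remarks on the chemistry (assumptions)**
- The SMILES corresponds to (2R,3R,2''S); with these descriptors H-2 and H-3 of the upper ring C are cis.
- No descriptor is attached to the C3–C8'' bond, so its rotamers are treated as interconverting in the target.
- Zinc reagent 4 and half-ester 7 are taken as purchased reagents.

Unprimed locants refer to the upper unit and double-primed locants to the lower unit. "Chain carbon n" is carbon n of the octanoate chain of 15. "Tri-O-benzylapigenin-8-yl" stands for 5,7-bis(benzyloxy)-2-[4-(benzyloxy)phenyl]-4-oxo-4H-chromen-8-yl.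

## Analysis of the target

The target is a 3→8''-linked biflavanone: an upper 5,7-dihydroxyflavanone with a 3,4-dihydroxyphenyl group at C2 is bonded through C3 to C8'' of a lower 5,7-dihydroxyflavanone with a 4-hydroxyphenyl group at C2''. It has three stereocentres: C2 (R) and C3 (R) are adjacent in the upper ring C and carry their hydrogens cis, so the two aryl groups sit on one face, while C2'' (S) lies in the lower ring C, too far away to be set by relay. The cis C3 centre is α to the C4 ketone and epimerises to the more stable trans isomer with base or acid, and both pyranone rings can open by retro-oxa-Michael reaction under base, which would scramble C2 and C2''. Seven free phenols, two of them forming a catechol, make the final compound oxidation-prone and call for one mild global deprotection. The hardest bond is C3–C8'': it joins a tertiary carbon to an aryl carbon flanked by O1'' and the C7'' oxygen, and rotation about it is hindered, so a late coupling of two finished units is unattractive. The second difficulty is that the upper unit must be delivered as the less stable cis isomer with absolute control in a molecule that already holds another flavanone. The strategy rests on ring A of the upper unit (C4a to C8a): C4a bears the C4 ketone, C5, C7 and C8a bear oxygen, and C6 and C8 bear hydrogen, which is the acylphloroglucinol pattern that a linear 3,5,7-trioxo ester gives on Claisen ring closure. If ring A is built this way, the lower unit only has to arrive as an arylacetyl group in which C3–C8'' is a plain CH2–aryl bond.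

## Retrosynthetic reasoning

**26 from 25.** The seven O–benzyl bonds are cut last. One neutral hydrogenolysis frees all phenols without exposing the cis C3 centre or either C2 centre to acid or base.

**25 from 24.** The C2–H and C3–H bonds of the upper ring C are cut together. Syn addition of hydrogen to the C2=C3 bond of a 2,3-diarylchromone is the direct way to the cis isomer, and a chiral catalyst must choose the face. This is placed as late as possible because the cis centre is the most fragile element of the molecule.

**24 from 22.** The C2''–H and C3''–H bonds of the lower ring C are cut. The lower flavone in 22 is a trisubstituted enone and the upper chromone a tetrasubstituted one, so a conjugate reduction should touch only the lower unit. The order is also forced by reactivity: once the upper unit is a ketone, hydride catalysts would attack it.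

**22 from 20, and 20 from 17 and 18.** O1–C2 and C2–C3 of the upper ring C are cut. The chromone comes from an ortho-acyloxy deoxybenzoin by acyl shift and cyclodehydration, which brings the catechol ring in as acid 18 and keeps every intermediate flat and base-stable.

**17 from 16.** Two of the three phenols of ring A are capped as benzyl ethers. The third, hydrogen-bonded to the ketone, is left free as the future O1.

**16 from 14 (through 15).** The C4a–C5 bond of ring A is cut. This opens ring A to a linear trioxo ester, masked as dioxinone 14, and turns the lower unit into an arylacetyl starter group. What is gained is that no phloroglucinol has to be acylated and no coupling is needed at the congested C8''. The forward reaction must fold the chain by Claisen condensation and not by aldol closure or lactonisation.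

**14 from 13, and 13 from 6 and 11.** The bond between the arylacetyl carbonyl (the future C4) and the chain carbon that becomes C4a is cut. Acid 6 acylates the β-keto ester carbon of 11, and the allyl ester is then removed with loss of carbon dioxide. A weakly basic, chelation-controlled acylation is chosen because the arylacetyl donor has an acidic benzylic CH2 that a strongly basic carbanion would deprotonate instead of attacking.

**11 from 7 and 8.** The chain is cut at the 6-methyl carbon of dioxinone 8, which is acylated as its vinylogous enolate by the chloride of 7.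

**6 from 5, and 5 from 3 and 4.** The CH2–C8'' bond, which becomes C3–C8'' of the target, is cut. It is made by Negishi coupling of iodide 3 with the small zinc enolate 4 while C8'' still belongs to a simple flavone.

**3 from 2, and 2 from 1.** The C8''–I bond and the three benzyl ethers are removed, which leads back to apigenin 1.

## Alternatives that were turned down

**Alternative 1:** Ring C of the upper unit would be cut at O1–C2 and C3–C4, giving the ortho-quinone ketene A4 and the (Z)-diarylethene A2, which already carries the lower (2''S)-flavanone. A4 would be released with CsF from the silyl-protected benzoyl chloride A3. In the forward step the O1=C8a–C4a=C4 unit of A4 would add as a heterodiene across the (Z)-alkene in one suprafacial event and give A1, the hepta-O-benzyl ether of the target (identical with 25).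
- For it: ring C and both upper stereocentres would come in one step, and the cis relationship would follow from the alkene geometry. On relative configuration and on step count after the key step this plan is stronger than the chosen one.
- Against it: both alkene carbons carry electron-rich aryl groups, so nothing decides which one bonds to oxygen. Ketenes also tend to add to alkenes across the C=C bond in a [2+2] sense, and a stepwise zwitterionic path would erase the cis geometry. The facial choice would rest only on the remote C2'' centre, so the two cis diastereomers are expected. The lower flavanone would have to survive basic fluoride.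
- In its place the chosen route offers a ring-forming step with no regiochemical or stereochemical question, and a catalyst, not the substrate, decides each configuration.

**Alternative 2:** The cuts would be O1–C2 and C3–C8''. Zerovalent palladium (for example Pd(PPh3)4) would insert into the C–I bond of iodide 3. The arylpalladium species would activate the ortho-hydroxyaryl ynone A6 toward anti attack of the phenol (6-endo-dig, closing ring C), and reductive elimination would form C3–C8'' to give A5, which is the same compound as 22.
- For it: 22 would be reached from two simple halves in far fewer steps. On step economy this plan is clearly stronger.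
- Against it: the reductive elimination must join a vinyl carbon flanked by an aryl group and a carbonyl to an aryl carbon flanked by two oxygen substituents. 5-exo-dig closure to an aurone, base-induced cyclisation of A6 to the 3-unsubstituted flavone, and protodepalladation are all easier paths.
- Both plans then share the same reductive endgame. What the chosen route offers is that the hindered C3–C8'' bond is made early as a CH2–aryl bond with a small zinc enolate, so no step depends on forcing a fully ortho-substituted coupling.

**Alternative 3:** The cuts would be O1–C8a and C4–C4a. Fluoride would release aryne A10 from silyl triflate A9. The C2 alkoxide of the syn β-hydroxy ester A8 would add to the aryne and the resulting aryl anion would attack the ester, closing ring C to give the cis-(2R,3R) flavanone A7, in which the lower unit is still a flavone.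
- For it: the upper stereocentres would come from an acyclic aldol of an ester such as 5, where absolute and relative control are well developed. On that point it is stronger than the chosen route. The aryne regiochemistry is also favourable, because the alkoxide adds meta to the neighbouring benzyloxy group and places the anion next to it.
- Against it: A8 is a β-hydroxy ester with an acidic α-aryl C–H, so its alkoxide is prone to retro-aldol cleavage and epimerisation before it finds the aryne. A7 is formed with its labile cis C3 centre under basic fluoride. The lower flavone would then have to be reduced enantioselectively in the presence of the upper ketone, which hydride catalysts attack first.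
- The chosen route reduces the lower unit while the upper one is still an inert chromone, and creates the cis centres last under neutral conditions.

Key step: step 8

## Route

**Step 1**
Reactants: 1 apigenin
Product: 2 5,7,4'-tri-O-benzylapigenin
Conditions: BnBr (4.5 equiv), K2CO3 (6 equiv), n-Bu4NI (cat.), DMF, 80 °C
Reagents that add atoms: benzyl bromide, BrCc1ccccc1
Why: Williamson etherification of all three phenols; the hydrogen-bonded 5-OH reacts last, hence the excess of halide, the iodide catalyst and the heating. The flavone is inert to carbonate.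

**Step 2**
Reactants: 2 5,7,4'-tri-O-benzylapigenin
Product: 3 8-iodo-5,7,4'-tri-O-benzylapigenin
Conditions: I2 (1.1 equiv), CF3CO2Ag (1.1 equiv), CH2Cl2, 0 °C → rt, dark
Reagents that add atoms: iodine, II
Why: Electrophilic aromatic iodination; in 5,7-dialkoxyflavones the 5-alkoxy group is twisted by the peri carbonyl and attack goes to C8 (para to the 5-oxygen, ortho to the 7-oxygen and O1) in preference to C6. The 4-benzyloxyphenyl ring is deactivated by the pyranone.

**Step 3**
Reactants: 3 8-iodo-5,7,4'-tri-O-benzylapigenin; 4 (2-tert-butoxy-2-oxoethyl)zinc chloride (0.5 M in Et2O)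
Product: 5 tert-butyl (tri-O-benzylapigenin-8-yl)acetate
Conditions: 4 (2.5 equiv), Pd2(dba)3 (2.5 mol %), XPhos (10 mol %), THF, 60 °C
Reagents that add atoms: none
Why: Negishi coupling of a Reformatsky-type zinc enolate (palladium-catalysed α-arylation of an ester); the small CH2 nucleophile and a bulky biarylphosphine allow coupling at the doubly ortho-substituted C8, and the zinc reagent does not add to the pyranone carbonyl. This makes the future C3–C8'' bond.

**Step 4**
Reactants: 5 tert-butyl (tri-O-benzylapigenin-8-yl)acetate
Product: 6 (tri-O-benzylapigenin-8-yl)acetic acid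
Conditions: CF3CO2H/CH2Cl2 (1:4), 0 °C → rt
Reagents that add atoms: none
Why: Acidolysis of the tert-butyl ester by loss of isobutene (E1); aryl benzyl ethers, the peri 5-O-benzyl group included, tolerate brief exposure to cold dilute CF3CO2H.

**Step 5**
Reactants: 7 allyl hydrogen malonate; 8 2,2,6-trimethyl-4H-1,3-dioxin-4-one
Product: 11 allyl 4-(2,2-dimethyl-4-oxo-4H-1,3-dioxin-6-yl)-3-oxobutanoate, via allyl malonyl chloride 9 (not isolated), via lithium dienolate of the dioxinone 10 (not isolated)
Conditions: 7, (COCl)2, DMF (cat.), CH2Cl2, 0 °C → rt, concentrate; 8 (2.1 equiv), LiN(SiMe3)2 (2.1 equiv), THF, −78 °C; add 9, −78 → −40 °C; 1 M HCl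
Reagents that add atoms: none
Why: C-acylation of the vinylogous lithium enolate of the dioxinone at its γ-carbon (the 6-methyl) by a malonyl half-ester chloride. Two equivalents of enolate are used because the β-keto ester product is deprotonated as it forms.

**Step 6**
Reactants: 6 (tri-O-benzylapigenin-8-yl)acetic acid; 11 allyl 4-(2,2-dimethyl-4-oxo-4H-1,3-dioxin-6-yl)-3-oxobutanoate
Product: 13 allyl 2-[(tri-O-benzylapigenin-8-yl)acetyl]-4-(2,2-dimethyl-4-oxo-4H-1,3-dioxin-6-yl)-3-oxobutanoate, via arylacetyl chloride 12 (not isolated)
Conditions: 6, (COCl)2 (1.2 equiv), DMF (cat.), CH2Cl2, 0 °C, concentrate; 11 (1.1 equiv), MgCl2 (2 equiv), pyridine (2.5 equiv), CH2Cl2, 0 °C → rt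
Reagents that add atoms: none
Why: Soft-enolisation C-acylation: MgCl2 and pyridine form the chelated magnesium enolate of the β-keto allyl ester at its most acidic carbon, and the arylacetyl chloride acylates it on carbon. This weakly basic protocol is preferred to acylation of a ketone dianion because the arylacetyl donor has an acidic benzylic α-CH2.

**Step 7**
Reactants: 13 allyl 2-[(tri-O-benzylapigenin-8-yl)acetyl]-4-(2,2-dimethyl-4-oxo-4H-1,3-dioxin-6-yl)-3-oxobutanoate
Product: 14 6-[2,4-dioxo-5-(tri-O-benzylapigenin-8-yl)pentyl]-2,2-dimethyl-4H-1,3-dioxin-4-one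
Conditions: Pd(PPh3)4 (5 mol %), morpholine (2 equiv), THF, 0 °C → rt
Reagents that add atoms: none
Why: Zerovalent palladium ionises the allyl ester to a π-allyl complex (Tsuji–Trost deallylation), morpholine takes up the allyl group, and the β-keto acid loses CO2 at room temperature. The dioxinone and the benzyl ethers are untouched, and 14 is used at once.

**Step 8**
Reactants: 14 6-[2,4-dioxo-5-(tri-O-benzylapigenin-8-yl)pentyl]-2,2-dimethyl-4H-1,3-dioxin-4-one
Product: 16 2,4,6-trihydroxyphenyl (tri-O-benzylapigenin-8-yl)methyl ketone, via methyl trioxo ester 15 (not isolated)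
Conditions: MeOH (20 equiv), toluene, 105 °C (sealed tube); concentrate; Mg(OMe)2 (6 equiv), MeOH, rt → 50 °C; cold 1 M HCl
Reagents that add atoms: none
Why: At 105 °C the dioxinone undergoes a retro-[4+2] cycloreversion, losing acetone to give an acylketene that the methanol present captures as methyl 3,5,7-trioxo ester 15; toluene in a sealed tube is used because boiling methanol alone does not reach the temperature this cycloreversion needs. Mg(OMe)2 then converts 15 into a magnesium-chelated polyenolate in which the three ketone carbonyls are tied up as enolates, leaving the methyl ester as the only electrophilic carbonyl. Chain carbon 6, the methylene between the carbonyls at chain carbons 5 and 7 and the future C4a, attacks the ester carbon (chain carbon 1, the future C5) in a 6-exo-trig Claisen condensation; methoxide leaves and the cyclohexanetrione tautomerises to aromatic ring A, so the one new skeletal bond is C4a–C5. The closest known reaction type is the magnesium alkoxide-induced Claisen cyclisation of 3,5,7-trioxoalkanoates to acylphloroglucinols, preceded by the routine thermal opening of a dioxinone in the presence of an alcohol. No stereocentre is formed. The step needs C-acylation to beat three other closures: aldol attack of chain carbon 2 on the ketone at chain carbon 7 (a resorcylate), aldol attack of the benzylic chain carbon 8 on the ketone at chain carbon 3, and O-acylation of an enol oxygen by the ester (a 4-hydroxy-2-pyranone). Full enolisation under magnesium chelation removes the ketone electrophiles that both aldol modes need, the bulky tri-O-benzylapigenin-8-yl group shields chain carbons 7 and 8, and an ester under non-dehydrating conditions is a poor partner for lactonisation. Since ring A has hydrogen at both C6 and C8 and the same oxygen pattern in either sense, the fold cannot give a regioisomer, and the flavone with its benzyl ethers is inert to methoxide at this temperature.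

**Step 9**
Reactants: 16 2,4,6-trihydroxyphenyl (tri-O-benzylapigenin-8-yl)methyl ketone
Product: 17 2,4-bis(benzyloxy)-6-hydroxyphenyl (tri-O-benzylapigenin-8-yl)methyl ketone
Conditions: BnBr (2.1 equiv), K2CO3 (2.2 equiv), DMF, 0 °C → rt
Reagents that add atoms: benzyl bromide, BrCc1ccccc1
Why: Williamson etherification limited to two equivalents; the para OH and one ortho OH are alkylated, while the remaining ortho OH is held in a hydrogen bond to the ketone and is much less nucleophilic, as in the routine preparation of 2-hydroxy-4,6-dibenzyloxyaryl ketones.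

**Step 10**
Reactants: 17 2,4-bis(benzyloxy)-6-hydroxyphenyl (tri-O-benzylapigenin-8-yl)methyl ketone; 18 3,4-bis(benzyloxy)benzoic acid
Product: 20 3,5-bis(benzyloxy)-2-[(tri-O-benzylapigenin-8-yl)acetyl]phenyl 3,4-bis(benzyloxy)benzoate, via 3,4-bis(benzyloxy)benzoyl chloride 19 (not isolated)
Conditions: 18, (COCl)2, DMF (cat.), CH2Cl2, rt, concentrate; 17, Et3N (2 equiv), DMAP (0.2 equiv), CH2Cl2, 0 °C → rt
Reagents that add atoms: none
Why: DMAP-catalysed O-acylation of the only free phenol by the acid chloride made from 18; this installs the carbon that becomes C2 together with the catechol ring.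

**Step 11**
Reactants: 20 3,5-bis(benzyloxy)-2-[(tri-O-benzylapigenin-8-yl)acetyl]phenyl 3,4-bis(benzyloxy)benzoate
Product: 22 5,7-bis(benzyloxy)-2-[3,4-bis(benzyloxy)phenyl]-3-(tri-O-benzylapigenin-8-yl)-4H-chromen-4-one (hepta-O-benzyl 3,8''-biflavone), via 1,3-diketone 21 (not isolated)
Conditions: K2CO3 (4 equiv), dry DMF, 90 °C
Reagents that add atoms: none
Why: Baker–Venkataraman rearrangement: the deoxybenzoin enolate attacks the neighbouring aryl ester (O→C acyl shift) to give 1,3-diketone 21, whose phenoxide adds to the new aroyl carbonyl and loses water to close the pyranone. This is the known route from 2-aroyloxydeoxybenzoins to 2,3-diarylchromones and forms C2–C3 and O1–C2 of the upper ring C.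

**Step 12**
Reactants: 22 hepta-O-benzyl 3,8''-biflavone
Product: 24 hepta-O-benzyl (2''S)-2'',3''-dihydro-3,8''-biflavone (lower unit flavanone; upper unit 2,3-diarylchromone), via silyl enol ether 23 (not isolated)
Conditions: Cu(OAc)2·H2O (5 mol %), (S)-DTBM-SEGPHOS (5.5 mol %), (EtO)2MeSiH (1.3 equiv), toluene/THF, 0 °C → rt; then 1 M HCl/THF, 0 °C
Reagents that add atoms: none
Why: Copper hydride-catalysed asymmetric conjugate reduction, a reaction class established for β,β-disubstituted cyclic enones including 2-substituted chromones: the ligated copper hydride adds hydride to C2'' of the lower flavone and σ-bond metathesis with the silane releases silyl enol ether 23, which shields the new ketone from over-reduction until the acidic work-up. The ligand enantiomer is the one that delivers hydride to the Re face of C2'' (giving 2''S; the sense is to be confirmed on 2 as a model), and the tetrasubstituted upper C2=C3 bond is too hindered for hydrocupration.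

**Step 13**
Reactants: 24 hepta-O-benzyl (2''S)-2'',3''-dihydro-3,8''-biflavone
Product: 25 hepta-O-benzyl ether of the target (2R,3R,2''S)
Conditions: H2 (50 bar), [Ir(cod)(iPr-PHOX)][B(3,5-(CF3)2C6H3)4] (5 mol %), CH2Cl2, 40 °C
Reagents that add atoms: none
Why: Proposed new method: a cationic iridium N,P-ligand catalyst should bind the electron-rich tetrasubstituted C2=C3 bond of the upper chromone and pass both hydrogens of an iridium dihydride to one face by migratory insertion and reductive elimination, so the addition is syn and the 2-aryl and 3-aryl groups end up cis. The chiral pocket of the PHOX ligand is to select the Re face at C2 (giving 2R,3R; the ligand enantiomer is chosen accordingly), while the ketones, the lower flavanone and the benzyl ethers are inert to this catalyst class. The closest known reaction type is the iridium N,P-catalysed asymmetric hydrogenation of tetrasubstituted alkenes and of cyclic aryl enol ethers such as 4H-chromenes and benzofurans.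

**Step 14**
Reactants: 25 hepta-O-benzyl ether of the target (2R,3R,2''S)
Product: 26 target biflavanone CNP0105436.1 (2R,3R,2''S)
Conditions: H2 (1 atm), Pd(OH)2/C (20 wt %), EtOAc/MeOH (1:1), rt
Reagents that add atoms: none
Why: Hydrogenolysis of the seven benzyl ethers under neutral conditions; with no acid or base present the cis C3 centre and both C2 centres should keep their configuration, and the chelated aryl ketones are not reduced at 1 atm.

## Compound list

1 | apigenin | O=c1cc(-c2ccc(O)cc2)oc2cc(O)cc(O)c12 | starting material
2 | 5,7,4'-tri-O-benzylapigenin | O=c1cc(-c2ccc(OCc3ccccc3)cc2)oc2cc(OCc3ccccc3)cc(OCc3ccccc3)c12 | intermediate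
3 | 8-iodo-5,7,4'-tri-O-benzylapigenin | O=c1cc(-c2ccc(OCc3ccccc3)cc2)oc2c(I)c(OCc3ccccc3)cc(OCc3ccccc3)c12 | intermediate
4 | (2-tert-butoxy-2-oxoethyl)zinc chloride | CC(C)(C)OC(=O)C[Zn]Cl | starting material
5 | tert-butyl (tri-O-benzylapigenin-8-yl)acetate | CC(C)(C)OC(=O)Cc1c(OCc2ccccc2)cc(OCc2ccccc2)c2c(=O)cc(-c3ccc(OCc4ccccc4)cc3)oc12 | intermediate
6 | (tri-O-benzylapigenin-8-yl)acetic acid | OC(=O)Cc1c(OCc2ccccc2)cc(OCc2ccccc2)c2c(=O)cc(-c3ccc(OCc4ccccc4)cc3)oc12 | intermediate
7 | allyl hydrogen malonate | C=CCOC(=O)CC(=O)O | starting material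
8 | 2,2,6-trimethyl-4H-1,3-dioxin-4-one | CC1=CC(=O)OC(C)(C)O1 | starting material
9 | allyl malonyl chloride (allyl 3-chloro-3-oxopropanoate) | C=CCOC(=O)CC(=O)Cl | intermediate (not isolated)
10 | lithium 2,2-dimethyl-6-methylidene-6H-1,3-dioxin-4-olate | [Li]OC1=CC(=C)OC(C)(C)O1 | intermediate (not isolated)
11 | allyl 4-(2,2-dimethyl-4-oxo-4H-1,3-dioxin-6-yl)-3-oxobutanoate | C=CCOC(=O)CC(=O)CC1=CC(=O)OC(C)(C)O1 | intermediate
12 | (tri-O-benzylapigenin-8-yl)acetyl chloride | O=C(Cl)Cc1c(OCc2ccccc2)cc(OCc2ccccc2)c2c(=O)cc(-c3ccc(OCc4ccccc4)cc3)oc12 | intermediate (not isolated)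
13 | allyl 2-[(tri-O-benzylapigenin-8-yl)acetyl]-4-(2,2-dimethyl-4-oxo-4H-1,3-dioxin-6-yl)-3-oxobutanoate | C=CCOC(=O)C(C(=O)Cc1c(OCc2ccccc2)cc(OCc2ccccc2)c2c(=O)cc(-c3ccc(OCc4ccccc4)cc3)oc12)C(=O)CC1=CC(=O)OC(C)(C)O1 | intermediate
14 | 6-[2,4-dioxo-5-(tri-O-benzylapigenin-8-yl)pentyl]-2,2-dimethyl-4H-1,3-dioxin-4-one | CC1(C)OC(=O)C=C(CC(=O)CC(=O)Cc2c(OCc3ccccc3)cc(OCc3ccccc3)c3c(=O)cc(-c4ccc(OCc5ccccc5)cc4)oc23)O1 | intermediate (precursor of the key step)
15 | methyl 3,5,7-trioxo-8-(tri-O-benzylapigenin-8-yl)octanoate | COC(=O)CC(=O)CC(=O)CC(=O)Cc1c(OCc2ccccc2)cc(OCc2ccccc2)c2c(=O)cc(-c3ccc(OCc4ccccc4)cc3)oc12 | intermediate (not isolated)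
16 | 2,4,6-trihydroxyphenyl (tri-O-benzylapigenin-8-yl)methyl ketone | O=C(Cc1c(OCc2ccccc2)cc(OCc2ccccc2)c2c(=O)cc(-c3ccc(OCc4ccccc4)cc3)oc12)c1c(O)cc(O)cc1O | intermediate (product of the key step)
17 | 2,4-bis(benzyloxy)-6-hydroxyphenyl (tri-O-benzylapigenin-8-yl)methyl ketone | O=C(Cc1c(OCc2ccccc2)cc(OCc2ccccc2)c2c(=O)cc(-c3ccc(OCc4ccccc4)cc3)oc12)c1c(O)cc(OCc2ccccc2)cc1OCc1ccccc1 | intermediate
18 | 3,4-bis(benzyloxy)benzoic acid | O=C(O)c1ccc(OCc2ccccc2)c(OCc2ccccc2)c1 | starting material
19 | 3,4-bis(benzyloxy)benzoyl chloride | O=C(Cl)c1ccc(OCc2ccccc2)c(OCc2ccccc2)c1 | intermediate (not isolated)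
20 | 3,5-bis(benzyloxy)-2-[(tri-O-benzylapigenin-8-yl)acetyl]phenyl 3,4-bis(benzyloxy)benzoate | O=C(Cc1c(OCc2ccccc2)cc(OCc2ccccc2)c2c(=O)cc(-c3ccc(OCc4ccccc4)cc3)oc12)c1c(OC(=O)c2ccc(OCc3ccccc3)c(OCc3ccccc3)c2)cc(OCc2ccccc2)cc1OCc1ccccc1 | intermediate
21 | 1-[2,4-bis(benzyloxy)-6-hydroxyphenyl]-3-[3,4-bis(benzyloxy)phenyl]-2-(tri-O-benzylapigenin-8-yl)propane-1,3-dione | O=C(c1ccc(OCc2ccccc2)c(OCc2ccccc2)c1)C(c1c(OCc2ccccc2)cc(OCc2ccccc2)c2c(=O)cc(-c3ccc(OCc4ccccc4)cc3)oc12)C(=O)c1c(O)cc(OCc2ccccc2)cc1OCc1ccccc1 | intermediate (not isolated)
22 | hepta-O-benzyl 3,8''-biflavone: 5,7-bis(benzyloxy)-2-[3,4-bis(benzyloxy)phenyl]-3-(tri-O-benzylapigenin-8-yl)-4H-chromen-4-one | O=c1cc(-c2ccc(OCc3ccccc3)cc2)oc2c1c(OCc1ccccc1)cc(OCc1ccccc1)c2-c1c(-c2ccc(OCc3ccccc3)c(OCc3ccccc3)c2)oc2cc(OCc3ccccc3)cc(OCc3ccccc3)c2c1=O | intermediate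
23 | (2''S)-4''-[diethoxy(methyl)silyl]oxy-2''H-chromene form of 22 (silyl enol ether of the lower flavanone) | CCO[Si](C)(OCC)OC1=C[C@@H](c2ccc(OCc3ccccc3)cc2)Oc2c1c(OCc1ccccc1)cc(OCc1ccccc1)c2-c1c(-c2ccc(OCc3ccccc3)c(OCc3ccccc3)c2)oc2cc(OCc3ccccc3)cc(OCc3ccccc3)c2c1=O | intermediate (not isolated)
24 | hepta-O-benzyl (2''S)-2'',3''-dihydro-3,8''-biflavone (lower flavanone, upper 2,3-diarylchromone) | O=C1C[C@@H](c2ccc(OCc3ccccc3)cc2)Oc2c1c(OCc1ccccc1)cc(OCc1ccccc1)c2-c1c(-c2ccc(OCc3ccccc3)c(OCc3ccccc3)c2)oc2cc(OCc3ccccc3)cc(OCc3ccccc3)c2c1=O | intermediate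
25 | hepta-O-benzyl ether of the target, (2R,3R,2''S), upper ring C cis | O=C1C[C@@H](c2ccc(OCc3ccccc3)cc2)Oc2c1c(OCc1ccccc1)cc(OCc1ccccc1)c2[C@H]1C(=O)c2c(OCc3ccccc3)cc(OCc3ccccc3)cc2O[C@H]1c1ccc(OCc2ccccc2)c(OCc2ccccc2)c1 | intermediate
26 | CNP0105436.1, (2R,3R,2''S)-3,8''-biflavanone | O=C1C[C@@H](c2ccc(O)cc2)Oc2c1c(O)cc(O)c2[C@H]1C(=O)c2c(O)cc(O)cc2O[C@H]1c1ccc(O)c(O)c1 | target

## Step count and least certain steps

Total step count: 14. Longest linear sequence: 13 steps (1 to 26 through steps 1–4 and 6–14); step 5 is a one-step side branch.

**Step 13 (Proposed new method).**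
- What may go wrong: the catalyst may fail to coordinate and turn over at a tetrasubstituted C=C bond that carries two aryl groups, one of them ortho-disubstituted. Facial selectivity may be poor, because the two slowly rotating atropisomers of 24 about C3–C8'' shield opposite faces and one of them is mismatched with the catalyst. Acidic iridium hydrides may epimerise the new C3 centre.
- Fallback (known chemistry), from 24 to 26: heterogeneous hydrogenation with H2 (10–30 bar) over Pd(OH)2/C in EtOAc/MeOH, which adds hydrogen syn to chromone C=C bonds and cleaves the benzyl ethers in the same operation. Because C2'' is already fixed as S, the two cis products are diastereomers: 26 and its (2S,3S,2''S) isomer F1. They are separated by preparative reversed-phase HPLC under neutral or slightly acidic elution. This replaces steps 13 and 14.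

**Step 8 (key step).**
- What may go wrong: aldol closure of chain carbon 2 onto the ketone at chain carbon 7 or pyranone formation may outrun the Claisen mode if enolisation by magnesium is incomplete. The acylketene may be trapped internally by an enol oxygen before methanol reaches it. Methoxide may cleave the β-dicarbonyl chain by retro-Claisen reaction.
- Fallback, from 6 to 16, with a preformed aromatic ring A: 1,3,5-tris(methoxymethoxy)benzene F2 is lithiated between two of its ether groups with n-BuLi and transmetalated with ZnCl2 to [2,4,6-tris(methoxymethoxy)phenyl]zinc chloride F3. Acid 6 is converted to chloride 12 as in step 6 and coupled with F3 by Negishi acylation (Pd(PPh3)4, THF) to give 1-[2,4,6-tris(methoxymethoxy)phenyl]-2-(tri-O-benzylapigenin-8-yl)ethanone F4. The three acetal groups are removed with HCl in MeOH/THF at 40 °C to return 16. Steps 5–8 are bypassed.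

**Step 12.**
- What may go wrong: hydrocupration of the β-aryl vinylogous ester may be slow. The liberated flavanone carbonyl may be reduced further if the enolate is protonated before work-up. The copper enolate may lose the ring oxygen by β-elimination, which opens the ring to a chalcone and erases C2''. One atropisomer of 22 may respond poorly to the ligand.
- Fallback, from 22 to 24: asymmetric hydrogenation with Ru(cod)(2-methylallyl)2 and the chiral N-heterocyclic carbene generated from SINpEt·HBF4 and KOt-Bu (H2, toluene), a catalyst class established for flavones. It reduces the lower C2''=C3'' bond and then the C4'' carbonyl to the (2''S)-flavan-4''-ol F5. Oxidation of F5 with Dess–Martin periodinane buffered with pyridine returns 24.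

**Step 11.**
- What may go wrong: the acyl shift has to deliver the aroyl group to a carbon that bears the ortho-disubstituted aryl group. Ester cleavage back to 17 may win, or the sequence may stall at the 2-hydroxychromanone hemiketal.
- Fallback, from 17 to 22, skipping steps 10 and 11: condensation of 17 with 3,4-bis(benzyloxy)benzaldehyde F6 (piperidine, EtOH, reflux; Knoevenagel condensation followed by oxa-Michael closure) gives the racemic trans-2,3-diarylchroman-4-one F7. Dehydrogenation of F7 with I2 (cat.) in DMSO at 120 °C gives 22.

**Step 6.**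
- What may go wrong: pyridine may convert the arylacetyl chloride into the aryl ketene, which dimerises. The magnesium enolate may be acylated on oxygen or twice.
- Fallback, from 6 and 8 to 14, bypassing steps 5–7: 8 is acetylated through its lithium dienolate (LiN(SiMe3)2, AcCl) to 2,2-dimethyl-6-(2-oxopropyl)-4H-1,3-dioxin-4-one F8. Acid 6 is converted with carbonyldiimidazole to N-[(tri-O-benzylapigenin-8-yl)acetyl]imidazole F9. The dianion of F8 (LiN(i-Pr)2, 2 equiv, THF, −78 °C, then Et2Zn to temper its basicity) is acylated at its terminal carbon by F9 to give 14 directly.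

## Further compounds

F1 | step 13 | (2S,3S,2''S)-diastereomer of the target | O=C1C[C@@H](c2ccc(O)cc2)Oc2c1c(O)cc(O)c2[C@@H]1C(=O)c2c(O)cc(O)cc2O[C@@H]1c1ccc(O)c(O)c1
F2 | step 8 | 1,3,5-tris(methoxymethoxy)benzene | COCOc1cc(OCOC)cc(OCOC)c1
F3 | step 8 | [2,4,6-tris(methoxymethoxy)phenyl]zinc chloride | COCOc1cc(OCOC)c([Zn]Cl)c(OCOC)c1
F4 | step 8 | 1-[2,4,6-tris(methoxymethoxy)phenyl]-2-(tri-O-benzylapigenin-8-yl)ethanone | COCOc1cc(OCOC)c(C(=O)Cc2c(OCc3ccccc3)cc(OCc3ccccc3)c3c(=O)cc(-c4ccc(OCc5ccccc5)cc4)oc23)c(OCOC)c1
F5 | step 12 | hepta-O-benzyl (2''S,4''S)-flavan-4''-ol form of 24 (cis drawn; either C4'' epimer is oxidised to 24) | O[C@H]1C[C@@H](c2ccc(OCc3ccccc3)cc2)Oc2c1c(OCc1ccccc1)cc(OCc1ccccc1)c2-c1c(-c2ccc(OCc3ccccc3)c(OCc3ccccc3)c2)oc2cc(OCc3ccccc3)cc(OCc3ccccc3)c2c1=O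
F6 | step 11 | 3,4-bis(benzyloxy)benzaldehyde | O=Cc1ccc(OCc2ccccc2)c(OCc2ccccc2)c1
F7 | step 11 | trans-5,7-bis(benzyloxy)-2-[3,4-bis(benzyloxy)phenyl]-3-(tri-O-benzylapigenin-8-yl)chroman-4-one (racemic, one enantiomer drawn) | O=c1cc(-c2ccc(OCc3ccccc3)cc2)oc2c1c(OCc1ccccc1)cc(OCc1ccccc1)c2[C@H]1C(=O)c2c(OCc3ccccc3)cc(OCc3ccccc3)cc2O[C@@H]1c1ccc(OCc2ccccc2)c(OCc2ccccc2)c1
F8 | step 6 | 2,2-dimethyl-6-(2-oxopropyl)-4H-1,3-dioxin-4-one | CC(=O)CC1=CC(=O)OC(C)(C)O1
F9 | step 6 | N-[(tri-O-benzylapigenin-8-yl)acetyl]imidazole | O=C(Cc1c(OCc2ccccc2)cc(OCc2ccccc2)c2c(=O)cc(-c3ccc(OCc4ccccc4)cc3)oc12)n1ccnc1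
A1 | alternative 1 | hepta-O-benzyl ether of the target, (2R,3R,2''S) (identical with 25) | O=C1C[C@@H](c2ccc(OCc3ccccc3)cc2)Oc2c1c(OCc1ccccc1)cc(OCc1ccccc1)c2[C@H]1C(=O)c2c(OCc3ccccc3)cc(OCc3ccccc3)cc2O[C@H]1c1ccc(OCc2ccccc2)c(OCc2ccccc2)c1
A2 | alternative 1 | (2S)-5,7-bis(benzyloxy)-2-[4-(benzyloxy)phenyl]-8-{(Z)-2-[3,4-bis(benzyloxy)phenyl]ethenyl}chroman-4-one | O=C1C[C@@H](c2ccc(OCc3ccccc3)cc2)Oc2c1c(OCc1ccccc1)cc(OCc1ccccc1)c2/C=C\c1ccc(OCc2ccccc2)c(OCc2ccccc2)c1
A3 | alternative 1 | 2,4-bis(benzyloxy)-6-[(tert-butyldimethylsilyl)oxy]benzoyl chloride | O=C(Cl)c1c(O[Si](C)(C)C(C)(C)C)cc(OCc2ccccc2)cc1OCc1ccccc1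
A4 | alternative 1 | 3,5-bis(benzyloxy)-6-(oxomethylidene)cyclohexa-2,4-dien-1-one (ortho-quinone ketene) | O=C=C1C(=O)C=C(OCc2ccccc2)C=C1OCc1ccccc1
A5 | alternative 2 | hepta-O-benzyl 3,8''-biflavone (identical with 22) | O=c1cc(-c2ccc(OCc3ccccc3)cc2)oc2c1c(OCc1ccccc1)cc(OCc1ccccc1)c2-c1c(-c2ccc(OCc3ccccc3)c(OCc3ccccc3)c2)oc2cc(OCc3ccccc3)cc(OCc3ccccc3)c2c1=O
A6 | alternative 2 | 1-[2,4-bis(benzyloxy)-6-hydroxyphenyl]-3-[3,4-bis(benzyloxy)phenyl]prop-2-yn-1-one | O=C(C#Cc1ccc(OCc2ccccc2)c(OCc2ccccc2)c1)c1c(O)cc(OCc2ccccc2)cc1OCc1ccccc1
A7 | alternative 3 | cis-(2R,3R)-5,7-bis(benzyloxy)-2-[3,4-bis(benzyloxy)phenyl]-3-(tri-O-benzylapigenin-8-yl)chroman-4-one | O=c1cc(-c2ccc(OCc3ccccc3)cc2)oc2c1c(OCc1ccccc1)cc(OCc1ccccc1)c2[C@H]1C(=O)c2c(OCc3ccccc3)cc(OCc3ccccc3)cc2O[C@H]1c1ccc(OCc2ccccc2)c(OCc2ccccc2)c1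
A8 | alternative 3 | methyl (2R,3R)-3-[3,4-bis(benzyloxy)phenyl]-3-hydroxy-2-(tri-O-benzylapigenin-8-yl)propanoate (syn) | O=c1cc(-c2ccc(OCc3ccccc3)cc2)oc2c1c(OCc1ccccc1)cc(OCc1ccccc1)c2[C@H]([C@@H](O)c1ccc(OCc2ccccc2)c(OCc2ccccc2)c1)C(=O)OC
A9 | alternative 3 | 3,5-bis(benzyloxy)-2-(trimethylsilyl)phenyl trifluoromethanesulfonate | C[Si](C)(C)c1c(OCc2ccccc2)cc(OCc2ccccc2)cc1OS(=O)(=O)C(F)(F)F
A10 | alternative 3 | 3,5-bis(benzyloxy)benzyne | C1#CC(OCc2ccccc2)=CC(OCc2ccccc2)=C1
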